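In a one-step world the substrate of this flask, with a forward half-life of 0.091 h against reagent as charged, passes through 44.1 half-lives in the run, and conversion is no question.

substrate 1.5 M; reagent 1.50 M; time 4.0 h

    crystals ⇌ product, rate k1*(cs1 - [product]) while solid is left; crystals form when [product] > cs1 (cs1 = 0.084 M, k1 = 0.10 min⁻¹)
    substrate + reagent ⇌ adduct (K2 = 2.9 M⁻¹, k2 = 0.085 M⁻¹ min⁻¹)
    adduct → product (k3 = 0.0022 min⁻¹)

- amount of product and crystals together at 4.0 h, in percent of the substrate charged
- the change that raises the amount of product and crystals together at 4.0 h, in percent of the substrate charged most ("none" if none brings more than 2 percentage points) (east / north-west / south-east / none)
- amount of product and crystals together at 4.0 h, in percent of the substrate charged, after south-east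

Yet the equilibrium constant of step 2 times the substrate charge is 4.3. With equal charges, the bound share of the charge divided by the square of the unbound share equals that number, which gives

bound share = 62.2%

So the half-life of 0.091 h counts the forward rate alone, and the pre-equilibrium, reckoned before any product forms, leaves 37.8% of the charge unbound. Step 2 is quick beside step 3, 0.091 h against an adduct half-life of 5.3 h, so substrate and adduct drain as one pool, and its bound share feeds step 3. Hence the number to carry is the drain count, the bound share held at this reckoned value times the run time over the adduct half-life:

drain count = 0.474

product and crystals = 28.0%

Step 1 has no place in this count, so this reckoning keeps 28.0% after south-east. East raises the bound share to 83.5%, which gains 7.7 percentage points.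

The forecast stands lower than this reckoning, at 26.5%. It names east and gives 26.5% after south-east, holding that “solubility and dissolution rate change the split between them but not their total”.

The simulation gives 26.4%, east with 8.6 points, and 26.4% after south-east; north-west brings 0 points. With the rate constant of step 3 doubled, the flask gives 44.4%, away from the forecast's figure. The drain count of 0.474 reckons 1.6 points above the simulated flask. The neighbouring flask has the same charges and so the same reckoned bound share, but is left until 1.5 h. Its drain count is 0.178, which reckons 11.6%, and that flask reads 10.7%.

All constants were drawn at random within sensible limits; the run is a simulation.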